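**Retrosynthetic overview** (locants are those of the 1H-isochromene core: C1 = OCH2, O2, C3, C4, C4a, C5 = CH2, C6 = CH–O-acyl, C7 = C(CH3)OH, C8 = C=O, C8a)

1. The pyran ring is disconnected last (O2–C3, 6-endo addition of the C1 hydroxyl to a C4≡C3 ynenone); before it, the C6 orsellinate is cut by Mitsunobu esterification with inversion.
2. Enabling feature: on the carbocycle (C4a, C5, C6, C7, C8, C8a) the carbon C1 on C8a and the oxygen on C6 are 1,4-related. Joining them as O–C(=O) reveals a 2-oxabicyclo[2.2.2]oct-5-en-3-one, the cycloadduct of a 2-pyranone; hydride reduction of that bridge later gives C1H2OH and C6–OH together.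
3. Key disconnection C6–C7 / C8–C8a: inverse-demand [4+2] of a 4-alkynyl-2-pyranone (C6 = electrophilic oxygen-bearing terminus, C8a = terminus next to the carbonyl) with the ketene silyl acetal of the lactic acid–pivalaldehyde dioxolanone. In that partner C7(CH3)(O) is the nucleophilic carbon and C8 the acetal carbon (masked ketone); the acetal centre relays the lactic acid configuration to C7.
4. Ring order: 2-pyranone (temporary ring, from alkyne–alkynoate cross-addition and enol lactonisation), then the carbocycle (key step), then the bridge is cut, then the pyran ring is closed.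

Key step: step 7

Remark: TBS = tert-butyldimethylsilyl, TBDPS = tert-butyldiphenylsilyl; the five starting materials and ethyl chloroformate are taken as purchased; the cycloaddition is assumed to follow the endo mode usual for oxygenated dienophiles with 2-pyranones, which is why C6 is inverted in step 11.

Step 1
Reactants: 1 (E)-pent-2-en-4-yn-1-ol
Product: 2 tert-butyl{[(E)-pent-2-en-4-yn-1-yl]oxy}diphenylsilane
Conditions: TBDPSCl, imidazole, CH2Cl2, 0 °C to rt
Reagents that add atoms: tert-butyl(chloro)diphenylsilane (TBDPSCl), CC(C)(C)[Si](Cl)(c1ccccc1)c1ccccc1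
Why: Imidazole-promoted silyl ether formation on a primary allylic alcohol; TBDPS is chosen because it should survive the acid of step 4 and fall with fluoride in step 12.

Step 2
Reactants: 3 4,4-diethoxybut-1-yne; 4 ethyl chloroformate
Product: 6 ethyl 5,5-diethoxypent-2-ynoate, via lithium acetylide 5 (not isolated)
Conditions: BuLi, THF, −78 °C; then 4, −78 to 0 °C
Reagents that add atoms: none
Why: Acylation of a lithium acetylide with a chloroformate is the standard route to alk-2-ynoates, and the diethyl acetal is inert to BuLi.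

Step 3
Reactants: 2 tert-butyl{[(E)-pent-2-en-4-yn-1-yl]oxy}diphenylsilane; 6 ethyl 5,5-diethoxypent-2-ynoate
Product: 7 ethyl (2E,6E)-8-(tert-butyldiphenylsilyloxy)-3-(2,2-diethoxyethyl)octa-2,6-dien-4-ynoate
Conditions: Pd(OAc)2 (3 mol%), tris(2,6-dimethoxyphenyl)phosphine (3 mol%), toluene, rt
Reagents that add atoms: none
Why: Palladium-catalysed cross-addition of a terminal alkyne to an alkynoate puts the alkynyl group on the β-carbon and delivers H and alkynyl cis, so the ester and the acetal-bearing CH2 should end up cis on the new double bond, as the lactonisation of step 4 requires.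

Step 4
Reactants: 7 ethyl (2E,6E)-8-(tert-butyldiphenylsilyloxy)-3-(2,2-diethoxyethyl)octa-2,6-dien-4-ynoate
Product: 9 4-[(3E)-5-(tert-butyldiphenylsilyloxy)pent-3-en-1-yn-1-yl]-2H-pyran-2-one, via aldehyde 8 (not isolated)
Conditions: TsOH·H2O (0.2 equiv), acetone/H2O, rt; then toluene, 80 °C, removal of EtOH
Reagents that add atoms: water, O
Why: Acetal hydrolysis gives the 5-oxopent-2-enoate, whose dienol is held next to the cis ester and should close with loss of ethanol to the 2-pyranone (acid-catalysed enol lactonisation), the stable ring driving the sequence.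

Step 5
Reactants: 10 (S)-lactic acid; 11 pivalaldehyde
Product: 12 (2S,5S)-2-tert-butyl-5-methyl-1,3-dioxolan-4-one
Conditions: TsOH (cat.), H2SO4 (cat.), pentane, reflux with azeotropic removal of water; crystallisation at −78 °C
Reagents that add atoms: none
Why: Acid-catalysed acetalisation of the α-hydroxy acid gives the cis dioxolanone as the favoured, crystalline isomer, which stores the lactic acid configuration in the new acetal centre (self-regeneration of stereocentres).

Step 6
Reactants: 12 (2S,5S)-2-tert-butyl-5-methyl-1,3-dioxolan-4-one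
Product: 14 tert-butyl{[(2S)-2-tert-butyl-5-methyl-1,3-dioxol-4-yl]oxy}dimethylsilane, via lithium enolate 13 (not isolated)
Conditions: LiN(iPr)2, THF, −78 °C; then TBSCl, DMPU, −78 to 0 °C; non-aqueous work-up
Reagents that add atoms: tert-butyl(chloro)dimethylsilane (TBSCl), CC(C)(C)[Si](C)(C)Cl
Why: Kinetic deprotonation and O-silylation of the lithium enolate is standard ketene silyl acetal formation; the former C5 centre becomes trigonal while the (S)-acetal carbon is untouched.

Step 7
Reactants: 9 4-[(3E)-5-(tert-butyldiphenylsilyloxy)pent-3-en-1-yn-1-yl]-2H-pyran-2-one; 14 tert-butyl{[(2S)-2-tert-butyl-5-methyl-1,3-dioxol-4-yl]oxy}dimethylsilane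
Product: 15 (6S,7R,8R,8aR)-bridged lactone cycloadduct (full description in the compound list)
Conditions: 14 (2.5 equiv), CH2Cl2, 12 kbar, 25 °C
Reagents that add atoms: none
Why: Inverse-electron-demand Diels–Alder reaction: the HOMO of the fully oxygenated ketene silyl acetal 14 and the LUMO of 2-pyranone 9 combine in an asynchronous suprafacial [4+2] addition in which the nucleophilic carbon of 14 (future C7) bonds to the electrophilic, oxygen-bearing diene terminus (future C6) ahead of the union of the acetal carbon (future C8) with the carbonyl-flanked terminus (future C8a). The closest known reaction type is the pressure-promoted cycloaddition of 2-pyranones with ketene acetals and enol ethers, which at ambient temperature keeps the CO2 bridge as a 2-oxabicyclo[2.2.2]oct-5-en-3-one. One ring is closed, the carbocycle, by [4+2] cycloaddition across the two termini of the pyranone diene, while the lactone bridge and the dioxolane ring are carried in by the partners. C7 should be set by approach of the diene to the dioxole face opposite the tert-butyl group on the (S)-acetal carbon, which hands the lactic acid configuration back to C7; C6 and C8a follow from suprafacial addition to the flat diene combined with endo placement of the dioxole ring under C4a=C5 (OTBS and CH3 over the unhindered lactone bridge), and the C8 ketal centre is fixed by the cis ring fusion. The step needs regiocontrol, secured by the matched polarisation of both partners (acetal carbon as the cationic end of the dienophile, C6 as the δ-electrophilic end of the pyranone), and survival of the bridge, secured by running at 25 °C under pressure, below the temperature of CO2 extrusion. The endo adduct carries the bridge oxygen on C6 trans to the oxygen on C7, which step 11 turns into the cis arrangement of the target by inversion.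

Step 8
Reactants: 15 (6S,7R,8R,8aR)-bridged lactone cycloadduct
Product: 16 (6S,7R,8R,8aS)-diol with C1H2OH on C8a and OH on C6
Conditions: LiBH4, THF, 0 °C to rt
Reagents that add atoms: none
Why: LiBH4 reduces the lactone to the diol (ester reduction) and should leave the silyl ketal, the acetal and the enyne alone (no hydrometalation of the enyne as with LiAlH4); no stereocentre is created.

Step 9
Reactants: 16 (6S,7R,8R,8aS)-diol
Product: 17 C1 TBS ether of 16 with free C6 hydroxyl
Conditions: TBSCl (1.05 equiv), imidazole, CH2Cl2, 0 °C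
Reagents that add atoms: tert-butyl(chloro)dimethylsilane (TBSCl), CC(C)(C)[Si](C)(C)Cl
Why: Silylation with one equivalent of TBSCl should be selective for the primary C1 hydroxyl over the secondary C6 hydroxyl next to the quaternary C7.

Step 10
Reactants: 18 orsellinic acid (2,4-dihydroxy-6-methylbenzoic acid)
Product: 20 2,4-bis(tert-butyldimethylsilyloxy)-6-methylbenzoic acid, via tris-silyl derivative 19 (not isolated)
Conditions: TBSCl (3.5 equiv), imidazole, DMF, rt; then AcOH/THF/H2O, 0 °C
Reagents that add atoms: tert-butyl(chloro)dimethylsilane (TBSCl), CC(C)(C)[Si](C)(C)Cl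
Why: Exhaustive silylation followed by selective hydrolysis of the labile silyl ester is the usual way to O-silylated hydroxybenzoic acids.

Step 11
Reactants: 17 C1 TBS ether with free C6 hydroxyl; 20 2,4-bis(tert-butyldimethylsilyloxy)-6-methylbenzoic acid
Product: 21 (6R,7R,8R,8aS)-C6 ester (C6 inverted)
Conditions: PPh3, DIAD, toluene, 0 °C to rt
Reagents that add atoms: none
Why: Mitsunobu esterification: the carboxylate of the acidic 2,6-disubstituted benzoic acid 20 (hindered at carbon, not at oxygen) should displace the C6 oxyphosphonium with inversion to give the 6R ester cis to the C7 oxygen, and elimination cannot compete because C7 is quaternary and C5 is vinylic.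

Step 12
Reactants: 21 (6R,7R,8R,8aS)-C6 ester
Product: 23 (6R,7R)-ynenone tetraol ester (pyran-seco form of the target), via deconjugated ketone 22 (not isolated)
Conditions: HF·pyridine, pyridine, THF, 0 °C to rt
Reagents that add atoms: none
Why: Acidic fluoride should cleave all five silyl groups; loss of TBS from the C8 ketal oxygen leaves a hemiketal that collapses to the C8 ketone and releases pivalaldehyde and the C7 hydroxyl, after which enolisation of the doubly activated C8a–H moves the double bond from C4a=C5 into conjugation (C4a=C8a), a thermodynamically driven isomerisation that creates no stereocentre.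

Step 13
Reactants: 23 (6R,7R)-ynenone tetraol ester
Product: 24 Entonaemin A
Conditions: AuCl(PPh3) (5 mol%), AgOTf (5 mol%), THF, rt
Reagents that add atoms: none
Why: Gold-catalysed 6-endo-dig hydroalkoxylation (an oxa-Michael 1,6-addition to the ynenone): C3 is both the δ-carbon of the ynenone and the vinyl-stabilised alkyne terminus, so the C1 hydroxyl should attack there and give the pyran dienol ether under neutral conditions that spare the C6 ester, with no stereocentre formed.

**Compound list**

1 | (E)-pent-2-en-4-yn-1-ol | OC/C=C/C#C | starting material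
2 | tert-butyl{[(E)-pent-2-en-4-yn-1-yl]oxy}diphenylsilane | C#C/C=C/CO[Si](c1ccccc1)(c1ccccc1)C(C)(C)C | intermediate
3 | 4,4-diethoxybut-1-yne | C#CCC(OCC)OCC | starting material
4 | ethyl chloroformate | CCOC(=O)Cl | starting material
5 | (4,4-diethoxybut-1-yn-1-yl)lithium | [Li]C#CCC(OCC)OCC | intermediate (not isolated)
6 | ethyl 5,5-diethoxypent-2-ynoate | CCOC(=O)C#CCC(OCC)OCC | intermediate
7 | ethyl (2E,6E)-8-(tert-butyldiphenylsilyloxy)-3-(2,2-diethoxyethyl)octa-2,6-dien-4-ynoate (ester cis to the CH2CH(OEt)2 group) | CCOC(=O)/C=C(CC(OCC)OCC)/C#C/C=C/CO[Si](c1ccccc1)(c1ccccc1)C(C)(C)C | intermediate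
8 | ethyl (2E,6E)-8-(tert-butyldiphenylsilyloxy)-3-(2-oxoethyl)octa-2,6-dien-4-ynoate | CCOC(=O)/C=C(CC=O)/C#C/C=C/CO[Si](c1ccccc1)(c1ccccc1)C(C)(C)C | intermediate (not isolated)
9 | 4-[(3E)-5-(tert-butyldiphenylsilyloxy)pent-3-en-1-yn-1-yl]-2H-pyran-2-one | O=C1C=C(C#C/C=C/CO[Si](c2ccccc2)(c2ccccc2)C(C)(C)C)C=CO1 | intermediate
10 | (S)-lactic acid | C[C@H](O)C(=O)O | starting material
11 | pivalaldehyde | CC(C)(C)C=O | starting material
12 | (2S,5S)-2-tert-butyl-5-methyl-1,3-dioxolan-4-one (cis) | C[C@@H]1O[C@H](C(C)(C)C)OC1=O | intermediate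
13 | lithium (2S)-2-tert-butyl-5-methyl-1,3-dioxol-4-olate | CC1=C([O-])O[C@@H](C(C)(C)C)O1.[Li+] | intermediate (not isolated)
14 | tert-butyl{[(2S)-2-tert-butyl-5-methyl-1,3-dioxol-4-yl]oxy}dimethylsilane | CC1=C(O[Si](C)(C)C(C)(C)C)O[C@@H](C(C)(C)C)O1 | intermediate
15 | bridged lactone, (6S,7R,8R,8aR): 2-oxabicyclo[2.2.2]oct-5-en-3-one in which O–C1(=O) spans C6 and C8a; C4a=C5 with the (3E)-5-(TBDPS-oxy)pent-3-en-1-ynyl arm on C4a; (2S)-2-tert-butyl-1,3-dioxolane cis-fused at C7 (CH3) and C8 (OTBS), ring oxygens anti to the lactone bridge | O=C1O[C@H]2C=C(C#C/C=C/CO[Si](c3ccccc3)(c3ccccc3)C(C)(C)C)[C@@H]1[C@]3(O[Si](C)(C)C(C)(C)C)O[C@@H](C(C)(C)C)O[C@]23C | intermediate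
16 | diol, (6S,7R,8R,8aS): cyclohexene (C4a=C5) with CH2OH on C8a, OH on C6 trans to the C7 oxygen, enynyl arm on C4a, dioxolane and OTBS at C7–C8 as in 15 | OC[C@@H]1C(C#C/C=C/CO[Si](c2ccccc2)(c2ccccc2)C(C)(C)C)=C[C@H](O)[C@@]2(C)O[C@H](C(C)(C)C)O[C@@]12O[Si](C)(C)C(C)(C)C | intermediate
17 | C1 TBS ether of 16, (6S,7R,8R,8aS), free C6 hydroxyl | CC(C)(C)[Si](C)(C)OC[C@@H]1C(C#C/C=C/CO[Si](c2ccccc2)(c2ccccc2)C(C)(C)C)=C[C@H](O)[C@@]2(C)O[C@H](C(C)(C)C)O[C@@]12O[Si](C)(C)C(C)(C)C | intermediate
18 | orsellinic acid (2,4-dihydroxy-6-methylbenzoic acid) | Cc1cc(O)cc(O)c1C(=O)O | starting material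
19 | tert-butyldimethylsilyl 2,4-bis(tert-butyldimethylsilyloxy)-6-methylbenzoate | Cc1cc(O[Si](C)(C)C(C)(C)C)cc(O[Si](C)(C)C(C)(C)C)c1C(=O)O[Si](C)(C)C(C)(C)C | intermediate (not isolated)
20 | 2,4-bis(tert-butyldimethylsilyloxy)-6-methylbenzoic acid | Cc1cc(O[Si](C)(C)C(C)(C)C)cc(O[Si](C)(C)C(C)(C)C)c1C(=O)O | intermediate
21 | C6 ester, (6R,7R,8R,8aS): 17 with C6 inverted and acylated by 2,4-bis(TBS-oxy)-6-methylbenzoate, ester oxygen cis to the C7 oxygen | CC(C)(C)[Si](C)(C)OC[C@@H]1C(C#C/C=C/CO[Si](c2ccccc2)(c2ccccc2)C(C)(C)C)=C[C@@H](OC(=O)c2c(C)cc(O[Si](C)(C)C(C)(C)C)cc2O[Si](C)(C)C(C)(C)C)[C@@]2(C)O[C@H](C(C)(C)C)O[C@@]12O[Si](C)(C)C(C)(C)C | intermediate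
22 | deconjugated ketone, (6R,7R,8aS): C8 ketone, C8a(H)–CH2OH, C4a=C5, (3E)-5-hydroxypent-3-en-1-ynyl arm on C4a, orsellinate on C6, C7(CH3)OH | OC[C@@H]1C(C#C/C=C/CO)=C[C@@H](OC(=O)c2c(C)cc(O)cc2O)[C@@](C)(O)C1=O | intermediate (not isolated)
23 | ynenone, (6R,7R): 2-(hydroxymethyl)-3-[(3E)-5-hydroxypent-3-en-1-ynyl]cyclohex-2-enone (C8a=C4a) with orsellinate on C6 and C7(CH3)OH | OCC1=C(C#C/C=C/CO)C[C@@H](OC(=O)c2c(C)cc(O)cc2O)[C@@](C)(O)C1=O | intermediate
24 | Entonaemin A, (6R,7R)-7-hydroxy-3-[(1E)-3-hydroxyprop-1-en-1-yl]-7-methyl-8-oxo-5,6,7,8-tetrahydro-1H-isochromen-6-yl 2,4-dihydroxy-6-methylbenzoate | Cc1cc(O)cc(O)c1C(=O)O[C@@H]1CC2=C(COC(/C=C/CO)=C2)C(=O)[C@]1(C)O | target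

**Step count and risk**

Total steps: 13. Longest linear sequence: 9 steps (steps 2, 3, 4, 7, 8, 9, 11, 12, 13, from 4,4-diethoxybut-1-yne).

Steps most likely to fail:

Step 7. What may go wrong: the fully substituted ketene acetal may add too slowly to the enyne-bearing pyranone, so that pressure-induced oligomerisation of the conjugated enyne arm, conjugate attack on that arm, or (on forcing) cycloreversion with loss of CO2 takes over. Fallback (order of events changed: ring first, arm second): the cycloaddition is run with 14 on the smaller, inductively more electron-poor 4-bromo-2H-pyran-2-one F1 (from 4-hydroxy-2H-pyran-2-one with Bu4NBr/P2O5 in hot toluene) under the same pressure regime, which should give the C4a-bromo bridged lactone F2. The arm is then attached by Sonogashira coupling of F2 with alkyne 2 (PdCl2(PPh3)2, CuI, Et3N, THF). This sets out from 14 and 2 and comes back at 15.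

Step 11. What may go wrong: displacement at the hindered allylic C6 oxyphosphonium by the bulky orsellinate may be outrun by ionisation to the enyne-stabilised allyl cation or by participation of the neighbouring acetal oxygen, eroding the inversion, or may not take place at all. Fallback (inversion and acylation separated): 17 is inverted under Mitsunobu conditions with the small, more acidic 4-nitrobenzoic acid (PPh3, DIAD) to the 4-nitrobenzoate F3. Methanolysis (K2CO3, MeOH) frees the C6-epimeric alcohol F4. Its lithium alkoxide (LiN(SiMe3)2, THF, −78 °C) is acylated with retention by 2,4-bis(tert-butyldimethylsilyloxy)-6-methylbenzoyl chloride F5, made from 20 with oxalyl chloride and catalytic DMF. This sets out from 17 and 20 and comes back at 21.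

Step 4. What may go wrong: under acid the doubly activated aldehyde 8 may shift its double bond into conjugation with the formyl group, self-condense, or lose the silyl ether faster than its dienol lactonises. Fallback (ring taken preformed, arm coupled): 2-oxo-2H-pyran-4-yl trifluoromethanesulfonate F6 (from 4-hydroxy-2H-pyran-2-one, Tf2O, Et3N) is joined to alkyne 2 by Sonogashira coupling (PdCl2(PPh3)2, CuI, Et3N, THF, rt). This sets out from 2 and comes back at 9; steps 2 and 3 then fall away.

**Further compounds**

F1 | step 7 | 4-bromo-2H-pyran-2-one | O=C1C=C(Br)C=CO1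
F2 | step 7 | C4a-bromo bridged lactone (15 with Br in place of the enynyl arm, same configuration) | O=C1O[C@H]2C=C(Br)[C@@H]1[C@]3(O[Si](C)(C)C(C)(C)C)O[C@@H](C(C)(C)C)O[C@]23C
F3 | step 11 | C6-inverted 4-nitrobenzoate of 17, (6R,7R,8R,8aS) | CC(C)(C)[Si](C)(C)OC[C@@H]1C(C#C/C=C/CO[Si](c2ccccc2)(c2ccccc2)C(C)(C)C)=C[C@@H](OC(=O)c2ccc(cc2)[N+](=O)[O-])[C@@]2(C)O[C@H](C(C)(C)C)O[C@@]12O[Si](C)(C)C(C)(C)C
F4 | step 11 | C6 epimer of 17, (6R,7R,8R,8aS), hydroxyl cis to the C7 oxygen | CC(C)(C)[Si](C)(C)OC[C@@H]1C(C#C/C=C/CO[Si](c2ccccc2)(c2ccccc2)C(C)(C)C)=C[C@@H](O)[C@@]2(C)O[C@H](C(C)(C)C)O[C@@]12O[Si](C)(C)C(C)(C)C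
F5 | step 11 | 2,4-bis(tert-butyldimethylsilyloxy)-6-methylbenzoyl chloride | Cc1cc(O[Si](C)(C)C(C)(C)C)cc(O[Si](C)(C)C(C)(C)C)c1C(Cl)=O
F6 | step 4 | 2-oxo-2H-pyran-4-yl trifluoromethanesulfonate | O=C1C=C(OS(=O)(=O)C(F)(F)F)C=CO1
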